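| flask | substrate | free enzyme | added ligand | temperature | remark | time |
|---|---|---|---|---|---|---|
| epsilon | 0.073 M | 0.51 µM | 0.35 µM | −40 °C | run made earlier |  |
| gamma | 0.073 M | 0.51 µM | 0.52 µM | −5 °C | run made earlier |  |
| green | 0.073 M | 0.51 µM | 0.70 µM | 25 °C |  | 80 min |
| red | 0.073 M | 0.51 µM | 0.70 µM | −5 °C |  | 80 min |
| grey | 0.073 M | 0.51 µM | 0.70 µM | −35 °C |  | 80 min |
| amber | 0.073 M | 0.51 µM | 0.70 µM |  | at 25 °C until 1.0 h, from then on at −35 °C | 80 min |

| run | time / min | target / % | substrate / % |
|---|---|---|---|
| epsilon | 150 | 98.7 | 1.5 |
| epsilon | 240 | 99.2 | 0.9 |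
| epsilon | 360 | 99.5 | 0.6 |
| epsilon | 600 | 99.9 | 0.8 |
| epsilon | 720 | 99.6 | 0.1 |
| epsilon | 1200 | 99.7 | 0.9 |
| epsilon | 1800 | 100.0 | 0 |
| gamma | 20.0 | 89.0 | 10.5 |
| gamma | 50.0 | 95.1 | 3.8 |
| gamma | 120 | 95.8 | 1.5 |
| gamma | 240 | 94.3 | 0.7 |
| gamma | 360 | 91.8 | 0.5 |

(scatter of a reading: 0.3 percentage points)

1. the flask that comes out highest in amount of target, in percent of the substrate charged, or "all alike" when all lie within 1.5 percentage points (green / red / grey / amber / all alike)
2. target at the end, in percent of the substrate charged, green
3. target at the end, in percent of the substrate charged, red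
4. target at the end, in percent of the substrate charged, grey
5. target at the end, in percent of the substrate charged, amber



1. The easy step is a plot: in the gamma run I divide the substrate charge by c(substrate) at each reading and follow that ratio against time. It starts at one, but the first instants go unseen, since the first reading, at 20.0 min, already shows substrate at 10.5%.

2. In the middle of the gamma run, the ratio climbs by 0.560 min⁻¹ between the first two readings. I call this the clearing pace, the rise of that ratio per minute. Between the next two readings it climbs by 0.576 min⁻¹, nearly the same, though the low reading carries its scatter. I read this straight line as second order in substrate, so c(substrate) is the concentration to watch.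

3. Late in the gamma run, target plus substrate sinks from 97.3% at 120 min to 92.3% at 360 min, so target is leaving. That sum is the second thing to watch.

4. Red has the temperature of the gamma run but more added ligand, and its ligand exceeds the enzyme charge by 0.190 µM. I assume that ligand takes enzyme out of work, so red's pace should lie below the gamma pace. My reckoning is therefore a floor that rests on this assumption: the ratio starts at one, and at the gamma pace red keeps 2.18% of its substrate at 80 min, so on the assumption it keeps at least that.

5. The forecast gives green 56%, red 96%, grey 97.8%, amber 65%, with grey highest. Its ground is “about 2% substrate remains at 80 min in every flask”. A similar figure is a value there, but for red here it is a floor on my assumption.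

6. The flasks give green 26.3%, red 92.5%, grey 72.3%, amber 37.1%, so red comes out highest, not grey. Grey still holds 27.7% of its substrate at the end. Red holds 6.14%, above my floor. Between 40.0 min and 80.0 min, red's ratio climbs by 0.217 min⁻¹, slower than the gamma pace, which makes it 0.387 of 0.560 min⁻¹.

    free enzyme → spent catalyst (k = 5.60 × 10⁻⁵ s⁻¹, Ea = 95.0 kJ mol⁻¹)
    free enzyme → unfolded enzyme (k = 2.27 × 10⁻⁶ s⁻¹, Ea = 239 kJ mol⁻¹)
    target → over-reaction product (k = 3.03 × 10⁻⁴ s⁻¹, Ea = 97.0 kJ mol⁻¹)
    substrate + free enzyme → target + free enzyme, rate k4*[substrate]^2*[free enzyme]/(1 + ([substrate]/Kh4)^2) (45.6 mM, k = 3.14 × 10⁶ M⁻² s⁻¹, Ea = 14.0 kJ mol⁻¹)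
    free enzyme + added ligand ⇌ idle complex, settled at all times (K = 4.19 × 10⁷ M⁻¹, ΔH = −12.0 kJ mol⁻¹)
    (constants at 25 °C)

7. The neighbour flask is green's charge run at 0 °C, with free enzyme at 6.43% of its charge at 80.0 min against 5.93% in red at 80.0 min. If the pace follows free enzyme, and I set aside the difference in temperature from red, it becomes 0.235 min⁻¹, which leaves 5.05% of the substrate at 80 min. The computed flask holds 4.98% substrate and 91.8% target.

(The runs come from a simulation for an exercise; the scatter is artificial.)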